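**Retrosynthetic overview**
- Last step: global debenzylation of the pentabenzyl bis-isoflavone (BCl3/pentamethylbenzene) frees the five phenols without touching the two aryl chlorides.
- Both pyranone rings (ring C of each isoflavone) are closed together, by acid cyclisation of a bis(β-keto dimethyl acetal) made by twofold oxidative 1,2-aryl shift of a bis-chalcone.
- Key C–C bonds (the future C2–C3 of each isoflavone): twofold Claisen–Schmidt aldol condensation of a diaryl ether dialdehyde with two equivalents of a chlorinated phloroacetophenone dibenzyl ether.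
- Dialdehyde: SNAr of 4-fluorobenzaldehyde with 4-benzyloxy-3-hydroxybenzaldehyde. Ketone: phloroacetophenone, 4,6-di-O-benzylation, then chlorination ortho to the chelated OH, which fixes Cl at the future C8.
- Ring order: the four benzene rings (rings A and B of each half) are bought; the two rings C are formed last and simultaneously.

Assumption: the target has no stereocentre or stereogenic axis, so no enantioselective step is needed. Intermediates 8, 10 and 11 are diastereomer mixtures whose stereocentres are erased again, so their SMILES carry no stereodescriptors.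

**Route**

Step 1
Reactants: 1 1-(2,4,6-trihydroxyphenyl)ethan-1-one (phloroacetophenone)
Product: 2 1-[2,4-bis(benzyloxy)-6-hydroxyphenyl]ethan-1-one
Conditions: BnBr (2.05 equiv), K2CO3 (2.2 equiv), DMF, 0 °C → rt
Reagents that add atoms: benzyl bromide, BrCc1ccccc1
Why: Williamson etherification in which the last ortho-OH is locked in a strong hydrogen bond to the acetyl carbonyl and is the least nucleophilic, so two equivalents of benzyl bromide alkylate only the para-OH and one ortho-OH.

Step 2
Reactants: 2 1-[2,4-bis(benzyloxy)-6-hydroxyphenyl]ethan-1-one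
Product: 3 1-[4,6-bis(benzyloxy)-3-chloro-2-hydroxyphenyl]ethan-1-one
Conditions: NCS (1.05 equiv), DMF, 0 °C → rt
Reagents that add atoms: N-chlorosuccinimide, O=C1CCC(=O)N1Cl
Why: Electrophilic aromatic chlorination of the phloroglucinol-type ring is expected ortho to the chelated free phenol, by analogy with the 3-halogenation of 2-hydroxy-4,6-dialkoxyacetophenones, which places Cl next to the oxygen that becomes O1 and hence at C8 of the chromone (confirmed by NOE from the remaining ring proton to both OCH2 groups).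

Step 3
Reactants: 4 3,4-dihydroxybenzaldehyde
Product: 5 4-(benzyloxy)-3-hydroxybenzaldehyde
Conditions: BnBr (1.0 equiv), NaHCO3 (1.2 equiv), DMF, 40 °C
Reagents that add atoms: benzyl bromide, BrCc1ccccc1
Why: Williamson etherification selective for the more acidic 4-OH (para to the formyl group), the only hydroxyl that the weak base NaHCO3 deprotonates appreciably.

Step 4
Reactants: 5 4-(benzyloxy)-3-hydroxybenzaldehyde; 6 4-fluorobenzaldehyde (1.1 equiv)
Product: 7 4-(benzyloxy)-3-(4-formylphenoxy)benzaldehyde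
Conditions: K2CO3 (1.5 equiv), DMF, 120 °C
Reagents that add atoms: none
Why: Nucleophilic aromatic substitution (SNAr) in which the phenoxide of 5 displaces fluoride para to the activating formyl group of 6 through a Meisenheimer complex, a standard diaryl ether synthesis that tolerates both aldehydes and the benzyl ether.

Step 5
Reactants: 7 4-(benzyloxy)-3-(4-formylphenoxy)benzaldehyde; 3 1-[4,6-bis(benzyloxy)-3-chloro-2-hydroxyphenyl]ethan-1-one (2.2 equiv)
Product: 9 E,E-bis-chalcone (each CHO of 7 converted into CH=CH–C(=O)–aryl with aryl = 4,6-bis(benzyloxy)-3-chloro-2-hydroxyphenyl), via bis-aldol adduct 8 (not isolated)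
Conditions: 50% aq. KOH (excess), EtOH/THF, rt, 48 h; then cold 1 M HCl
Reagents that add atoms: none
Why: Twofold intermolecular Claisen–Schmidt aldol condensation in which the potassium enolate of ketone 3 adds to each non-enolisable aldehyde of 7 and E1cB dehydration of the β-hydroxy ketone gives the conjugated E,E-bis-chalcone under thermodynamic control, forming the Cα–Cβ bonds that become C2–C3 of both isoflavones.

Step 6
Reactants: 9 E,E-bis-chalcone
Product: 10 bis(β-keto dimethyl acetal), each half being aryl–C(=O)–CH(Ar)–CH(OMe)2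
Conditions: Tl(NO3)3·3H2O (2.4 equiv), MeOH/HC(OMe)3/CH2Cl2, rt, 12–24 h; filter off TlNO3, aq. NaHCO3 wash
Reagents that add atoms: methanol, CO
Why: Oxidative rearrangement of chalcones by trivalent thallium (McKillop–Taylor procedure), in which methoxythallation of each enone double bond and 1,2-shift of the para-oxygenated aryl group with loss of monovalent thallium gives the 1,2-diaryl-3,3-dimethoxypropan-1-one, the new benzylic stereocentres being formed unselectively and erased in the next step.

Step 7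
Reactants: 10 bis(β-keto dimethyl acetal)
Product: 12 pentabenzyl bis-isoflavone (5,7-bis(benzyloxy)-8-chloroisoflavone units joined through the 4'-O–3' diaryl ether with the 4'-OBn group on the second ring B), via bis(2-methoxyisoflavanone) 11 (not isolated)
Conditions: conc. HCl (10 vol%), MeOH/THF, 60 °C, 3 h
Reagents that add atoms: none
Why: Acid-catalysed acetal exchange and elimination in which only the free 2'-OH flanked by chlorine (the 6'-oxygen stays benzylated) attacks the oxocarbenium ion to close ring C, and loss of methanol from the 2-methoxyisoflavanone aromatises the pyranone, so chlorine ends up at C8 of each isoflavone.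

Step 8
Reactants: 12 pentabenzyl bis-isoflavone
Product: 13 Bisoflavolin M
Conditions: BCl3 (1 M in CH2Cl2, 15 equiv), pentamethylbenzene (15 equiv), CH2Cl2, −78 → −30 °C; MeOH quench, aqueous work-up
Reagents that add atoms: none
Why: Lewis-acid debenzylation with pentamethylbenzene as a non-basic benzyl cation scavenger cleaves all five aryl benzyl ethers at low temperature without touching the aryl chlorides, the diaryl ether or the chromone C2=C3 bond and without the hot acid that could cause Wessely–Moser isomerisation of 8-chloro to 6-chloro.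

**Compound list**

1 | 1-(2,4,6-trihydroxyphenyl)ethan-1-one (phloroacetophenone) | CC(=O)c1c(O)cc(O)cc1O | starting material
2 | 1-[2,4-bis(benzyloxy)-6-hydroxyphenyl]ethan-1-one | CC(=O)c1c(O)cc(OCc2ccccc2)cc1OCc1ccccc1 | intermediate
3 | 1-[4,6-bis(benzyloxy)-3-chloro-2-hydroxyphenyl]ethan-1-one | CC(=O)c1c(O)c(Cl)c(OCc2ccccc2)cc1OCc1ccccc1 | intermediate
4 | 3,4-dihydroxybenzaldehyde | O=Cc1ccc(O)c(O)c1 | starting material
5 | 4-(benzyloxy)-3-hydroxybenzaldehyde | O=Cc1ccc(OCc2ccccc2)c(O)c1 | intermediate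
6 | 4-fluorobenzaldehyde | O=Cc1ccc(F)cc1 | starting material
7 | 4-(benzyloxy)-3-(4-formylphenoxy)benzaldehyde | O=Cc1ccc(Oc2cc(C=O)ccc2OCc2ccccc2)cc1 | intermediate
8 | bis-aldol adduct: 1-[4,6-bis(benzyloxy)-3-chloro-2-hydroxyphenyl]-3-{4-[2-(benzyloxy)-5-{3-[4,6-bis(benzyloxy)-3-chloro-2-hydroxyphenyl]-1-hydroxy-3-oxopropyl}phenoxy]phenyl}-3-hydroxypropan-1-one (not isolated, diastereomer mixture) | O=C(CC(O)c1ccc(Oc2cc(C(O)CC(=O)c3c(O)c(Cl)c(OCc4ccccc4)cc3OCc3ccccc3)ccc2OCc2ccccc2)cc1)c1c(O)c(Cl)c(OCc2ccccc2)cc1OCc1ccccc1 | intermediate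
9 | (2E)-1-[4,6-bis(benzyloxy)-3-chloro-2-hydroxyphenyl]-3-{4-[2-(benzyloxy)-5-{(1E)-3-[4,6-bis(benzyloxy)-3-chloro-2-hydroxyphenyl]-3-oxoprop-1-en-1-yl}phenoxy]phenyl}prop-2-en-1-one (E,E-bis-chalcone) | O=C(/C=C/c1ccc(Oc2cc(/C=C/C(=O)c3c(O)c(Cl)c(OCc4ccccc4)cc3OCc3ccccc3)ccc2OCc2ccccc2)cc1)c1c(O)c(Cl)c(OCc2ccccc2)cc1OCc1ccccc1 | intermediate
10 | 1-[4,6-bis(benzyloxy)-3-chloro-2-hydroxyphenyl]-2-{4-[2-(benzyloxy)-5-{1-[4,6-bis(benzyloxy)-3-chloro-2-hydroxyphenyl]-3,3-dimethoxy-1-oxopropan-2-yl}phenoxy]phenyl}-3,3-dimethoxypropan-1-one (bis(β-keto dimethyl acetal), diastereomer mixture) | COC(OC)C(C(=O)c1c(O)c(Cl)c(OCc2ccccc2)cc1OCc1ccccc1)c1ccc(Oc2cc(C(C(OC)OC)C(=O)c3c(O)c(Cl)c(OCc4ccccc4)cc3OCc3ccccc3)ccc2OCc2ccccc2)cc1 | intermediate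
11 | 5,7-bis(benzyloxy)-3-{4-[2-(benzyloxy)-5-(5,7-bis(benzyloxy)-8-chloro-2-methoxy-4-oxochroman-3-yl)phenoxy]phenyl}-8-chloro-2-methoxychroman-4-one (bis(2-methoxyisoflavanone), not isolated, diastereomer mixture) | COC1Oc2c(Cl)c(OCc3ccccc3)cc(OCc3ccccc3)c2C(=O)C1c1ccc(Oc2cc(C3C(OC)Oc4c(Cl)c(OCc5ccccc5)cc(OCc5ccccc5)c4C3=O)ccc2OCc2ccccc2)cc1 | intermediate
12 | 5,7-bis(benzyloxy)-3-{4-[2-(benzyloxy)-5-(5,7-bis(benzyloxy)-8-chloro-4-oxo-4H-chromen-3-yl)phenoxy]phenyl}-8-chloro-4H-chromen-4-one (pentabenzyl ether of the target) | O=c1c(-c2ccc(Oc3cc(-c4coc5c(Cl)c(OCc6ccccc6)cc(OCc6ccccc6)c5c4=O)ccc3OCc3ccccc3)cc2)coc2c(Cl)c(OCc3ccccc3)cc(OCc3ccccc3)c12 | intermediate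
13 | Bisoflavolin M: 8-chloro-3-{4-[5-(8-chloro-5,7-dihydroxy-4-oxo-4H-chromen-3-yl)-2-hydroxyphenoxy]phenyl}-5,7-dihydroxy-4H-chromen-4-one (achiral) | O=c1c(-c2ccc(Oc3cc(-c4coc5c(Cl)c(O)cc(O)c5c4=O)ccc3O)cc2)coc2c(Cl)c(O)cc(O)c12 | target

**Totals**

Total step count: 8. Longest linear sequence: 6 steps (steps 1, 2, 5, 6, 7, 8 from compound 1; equally steps 3 to 8 from compound 4).

**Steps most likely to fail, with fallbacks**

1. The chlorination in step 2 may give some of the 5-chloro isomer or dichlorination. The fallback sets out from 2 and comes back at 3. Iodination of 2 (N-iodosuccinimide, DMF, rt) is expected to be cleanly ortho to the chelated phenol and gives 1-[4,6-bis(benzyloxy)-2-hydroxy-3-iodophenyl]ethan-1-one F1, which is purified by crystallisation. Copper-mediated aromatic halogen exchange (CuCl, monovalent copper chloride, 4 equiv, DMF, 130 °C) then replaces iodine by chlorine at the same carbon and delivers 3.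

2. The twofold Claisen–Schmidt condensation in step 5 may stall at the mono-chalcone or be eroded by flavanone formation, because the enolate is generated next to a phenoxide on a hindered ring. The fallback sets out from 3 (with 7) and comes back at 9. The chelated phenol of 3 is masked (NaH, MOMCl, DMF, 0 °C) to give 1-[4,6-bis(benzyloxy)-3-chloro-2-(methoxymethoxy)phenyl]ethan-1-one F2. This fully etherified ketone condenses with dialdehyde 7 (KOH, EtOH/THF, rt) to the bis(methoxymethyl) ether of the E,E-bis-chalcone F3, which cannot cyclise. Mild acid (3 M HCl, MeOH/THF, 40 °C) then removes both MOM groups to give 9.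

3. The twofold oxidative rearrangement in step 6 may be incomplete or be accompanied by oxidation of the electron-rich ring A. The fallback sets out from 9 and comes back at 12, bypassing 10 and 11. Bis-chalcone 9 is cyclised (NaOAc, EtOH/THF, reflux) by oxa-Michael addition of the free 2'-OH to the bis-flavanone 5,7-bis(benzyloxy)-2-{4-[2-(benzyloxy)-5-(5,7-bis(benzyloxy)-8-chloro-4-oxochroman-2-yl)phenoxy]phenyl}-8-chlorochroman-4-one F4 (diastereomer mixture). Oxidative 2,3-aryl migration with the trivalent iodine reagent PhI(OH)OTs (2.5 equiv, MeCN, reflux) then converts each flavanone into the isoflavone and gives 12 directly.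

**Further compounds**

F1 | step 2 | 1-[4,6-bis(benzyloxy)-2-hydroxy-3-iodophenyl]ethan-1-one | CC(=O)c1c(O)c(I)c(OCc2ccccc2)cc1OCc1ccccc1
F2 | step 5 | 1-[4,6-bis(benzyloxy)-3-chloro-2-(methoxymethoxy)phenyl]ethan-1-one | CC(=O)c1c(OCOC)c(Cl)c(OCc2ccccc2)cc1OCc1ccccc1
F3 | step 5 | E,E-bis-chalcone 9 with both 2'-OH groups as methoxymethyl ethers | O=C(/C=C/c1ccc(Oc2cc(/C=C/C(=O)c3c(OCOC)c(Cl)c(OCc4ccccc4)cc3OCc3ccccc3)ccc2OCc2ccccc2)cc1)c1c(OCOC)c(Cl)c(OCc2ccccc2)cc1OCc1ccccc1
F4 | step 6 | 5,7-bis(benzyloxy)-2-{4-[2-(benzyloxy)-5-(5,7-bis(benzyloxy)-8-chloro-4-oxochroman-2-yl)phenoxy]phenyl}-8-chlorochroman-4-one (bis-flavanone, diastereomer mixture) | O=C1CC(c2ccc(Oc3cc(C4CC(=O)c5c(OCc6ccccc6)cc(OCc6ccccc6)c(Cl)c5O4)ccc3OCc3ccccc3)cc2)Oc2c(Cl)c(OCc3ccccc3)cc(OCc3ccccc3)c12
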